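**Retrosynthetic overview** (locants follow the azulene numbering of the target name, compound 24)
1. Target ⇐ aryl acetate 23 ⇐ diene 21, by a late Markovnikov hydration that makes the tertiary C3–O bond on the convex face of the cis-fused bicycle.
2. Seven-membered ring (formed last) ⇐ ring-closing metathesis of a methallyl group with the vinyl group of an allylic 3-methylbutanoate.
3. C8–O ester bond (key disconnection) ⇐ rhodium-catalysed branched addition of 3-methylbutanoic acid to an allene on the quaternary carbon; the allene comes from an ethynyl group.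
4. Five-membered ring (present from the start as 3-ethoxycyclopentenone) ⇐ asymmetric 1,4-methylation of an enynone with syn-aldol capture (sets C8a, C3a, C4), then enol triflate/isopropyl coupling.

Assumption: the SMILES is taken as drawn, i.e. (3S,3aS,4R,8S,8aR), a cis ring fusion with 8a-CH3, H-3a and 3-OH on one face and both acyloxy groups on the other.

**Route**

Step 1
Reactants: 1 3-methylbut-3-en-1-ol
Product: 2 3-methylbut-3-enal
Conditions: Dess–Martin periodinane, CH2Cl2, 0 °C to rt; solution used at once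
Reagents that add atoms: none
Why: Dess–Martin oxidation is neutral enough to give the β,γ-unsaturated aldehyde without moving the double bond into conjugation.

Step 2
Reactants: 3 3-ethoxycyclopent-2-en-1-one; 4 ethynyl(trimethyl)silane
Product: 6 3-[(trimethylsilyl)ethynyl]cyclopent-2-en-1-one, via lithium alkoxide 5 (not isolated)
Conditions: 4, n-BuLi, THF, −78 °C; then 3, −78 to 0 °C; then 1 M HCl, rt
Reagents that add atoms: water, O
Why: Stork–Danheiser sequence, in which 1,2-addition of the lithium acetylide to the vinylogous ester and acid hydrolysis with loss of ethanol give the transposed enynone.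

Step 3
Reactants: 6 3-[(trimethylsilyl)ethynyl]cyclopent-2-en-1-one; 2 3-methylbut-3-enal
Product: 9 (2S,3R)-2-[(1R)-1-hydroxy-3-methylbut-3-en-1-yl]-3-methyl-3-[(trimethylsilyl)ethynyl]cyclopentan-1-one, via bromomagnesium enolate 7 (not isolated), via titanium enolate 8 (not isolated)
Conditions: MeMgBr (1.05 equiv), Cu(OTf)2 (3 mol%), chiral imidazolinium chloride (NHC precursor) from (S,S)-1,2-diphenylethane-1,2-diamine (4 mol%), Et2O, −30 °C; then ClTi(OiPr)3, −78 °C; then 2, −78 °C; aq NH4Cl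
Reagents that add atoms: methylmagnesium bromide, C[Mg]Br
Why: Copper–NHC-catalysed asymmetric conjugate (1,4) addition of the Grignard reagent to the cyclic enynone sets the quaternary centre (R) under catalyst control (ligand enantiomer chosen accordingly), and the triisopropoxytitanium enolate then gives a syn-selective aldol addition in which the aldehyde enters C2 on the face of the slender alkynyl group, anti to the methyl group.

Step 4
Reactants: 9 (2S,3R)-2-[(1R)-1-hydroxy-3-methylbut-3-en-1-yl]-3-methyl-3-[(trimethylsilyl)ethynyl]cyclopentan-1-one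
Product: 10 (2S,3R)-2-[(1R)-1-{[tert-butyl(dimethyl)silyl]oxy}-3-methylbut-3-en-1-yl]-3-methyl-3-[(trimethylsilyl)ethynyl]cyclopentan-1-one
Conditions: TBSOTf, 2,6-lutidine, CH2Cl2, −78 °C
Reagents that add atoms: tert-butyldimethylsilyl trifluoromethanesulfonate, CC(C)(C)[Si](C)(C)OS(=O)(=O)C(F)(F)F
Why: Silylation of the β-hydroxy ketone at low temperature blocks retro-aldol and elimination in the enolisation that follows.

Step 5
Reactants: 10 (2S,3R)-2-[(1R)-1-{[tert-butyl(dimethyl)silyl]oxy}-3-methylbut-3-en-1-yl]-3-methyl-3-[(trimethylsilyl)ethynyl]cyclopentan-1-one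
Product: 12 (4R,5S)-5-[(1R)-1-{[tert-butyl(dimethyl)silyl]oxy}-3-methylbut-3-en-1-yl]-4-methyl-4-[(trimethylsilyl)ethynyl]cyclopent-1-en-1-yl trifluoromethanesulfonate, via potassium enolate 11 (not isolated)
Conditions: KN(SiMe3)2, THF, −78 °C; then PhNTf2, −78 to 0 °C
Reagents that add atoms: N-phenylbis(trifluoromethanesulfonimide), O=S(=O)(N(c1ccccc1)S(=O)(=O)C(F)(F)F)C(F)(F)F
Why: Kinetic deprotonation takes the unhindered CH2 rather than the tertiary α-CH next to the quaternary carbon, and O-triflation of that enolate fixes the double bond away from the ring-fusion carbon.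

Step 6
Reactants: 12 (4R,5S)-5-[(1R)-1-{[tert-butyl(dimethyl)silyl]oxy}-3-methylbut-3-en-1-yl]-4-methyl-4-[(trimethylsilyl)ethynyl]cyclopent-1-en-1-yl trifluoromethanesulfonate
Product: 13 tert-butyl(dimethyl){[(1R)-3-methyl-1-{(1S,5R)-5-methyl-2-(propan-2-yl)-5-[(trimethylsilyl)ethynyl]cyclopent-2-en-1-yl}but-3-en-1-yl]oxy}silane
Conditions: i-PrMgCl, Fe(acac)3 (5 mol%), THF/NMP, −20 °C
Reagents that add atoms: isopropylmagnesium chloride, CC(C)[Mg]Cl
Why: Iron-catalysed Kumada-type cross-coupling of alkenyl triflates takes secondary alkyl Grignard reagents at low temperature and leaves silyl ethers and silylalkynes untouched.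

Step 7
Reactants: 13 tert-butyl(dimethyl){[(1R)-3-methyl-1-{(1S,5R)-5-methyl-2-(propan-2-yl)-5-[(trimethylsilyl)ethynyl]cyclopent-2-en-1-yl}but-3-en-1-yl]oxy}silane
Product: 14 (1R)-1-[(1S,5R)-5-ethynyl-5-methyl-2-(propan-2-yl)cyclopent-2-en-1-yl]-3-methylbut-3-en-1-ol
Conditions: Bu4NF (3 equiv), THF, 0 °C to rt
Reagents that add atoms: none
Why: Fluoride-mediated desilylation cleaves the C(sp)–Si and O–Si bonds in one operation.

Step 8
Reactants: 14 (1R)-1-[(1S,5R)-5-ethynyl-5-methyl-2-(propan-2-yl)cyclopent-2-en-1-yl]-3-methylbut-3-en-1-ol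
Product: 16 (1R)-3-methyl-1-[(1R,5S)-5-methyl-5-(propa-1,2-dien-1-yl)-2-(propan-2-yl)cyclopent-2-en-1-yl]but-3-en-1-ol, via propargylic amine 15 (not isolated)
Conditions: (CH2O)n, CuI (0.5 equiv), Cy2NH, 1,4-dioxane, 100 °C
Reagents that add atoms: formaldehyde (as paraformaldehyde), C=O
Why: Crabbé homologation, in which the copper acetylide undergoes a Mannich reaction and the propargylic amine transfers hydride intramolecularly to give the terminal allene, tolerating the free secondary alcohol.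

Step 9
Reactants: 16 (1R)-3-methyl-1-[(1R,5S)-5-methyl-5-(propa-1,2-dien-1-yl)-2-(propan-2-yl)cyclopent-2-en-1-yl]but-3-en-1-ol; 17 4-(acetyloxy)benzoyl chloride
Product: 18 (1R)-3-methyl-1-[(1R,5S)-5-methyl-5-(propa-1,2-dien-1-yl)-2-(propan-2-yl)cyclopent-2-en-1-yl]but-3-en-1-yl 4-(acetyloxy)benzoate
Conditions: pyridine, DMAP (10 mol%), CH2Cl2, 0 °C to rt
Reagents that add atoms: none
Why: DMAP-catalysed acylation of the secondary alcohol proceeds with retention and caps the hydroxyl that would otherwise trap the allyl-rhodium intermediate of the next step.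

Step 10
Reactants: 18 (1R)-3-methyl-1-[(1R,5S)-5-methyl-5-(propa-1,2-dien-1-yl)-2-(propan-2-yl)cyclopent-2-en-1-yl]but-3-en-1-yl 4-(acetyloxy)benzoate; 19 3-methylbutanoic acid
Product: 20 (1R)-3-methyl-1-[(1S,5R)-5-methyl-5-{(1S)-1-[(3-methylbutanoyl)oxy]prop-2-en-1-yl}-2-(propan-2-yl)cyclopent-2-en-1-yl]but-3-en-1-yl 4-(acetyloxy)benzoate
Conditions: [Rh(cod)Cl]2 (2.5 mol%), (S,S)-DIOP (6 mol%), Cs2CO3 (10 mol%), ClCH2CH2Cl, 40 °C
Reagents that add atoms: none
Why: Proposed new method: catalyst-controlled, branched-selective addition of a carboxylic acid O–H across an allene that sits on a quaternary stereocentre, a substrate class not yet shown for this reaction; oxidative addition of the acid to monovalent rhodium gives a trivalent rhodium hydride, hydrometalation of the terminal C=C gives an allyl carboxylate complex, and inner-sphere C–O reductive elimination at the substituted terminus forms the allylic C–O bond (C8 of the target) with the (S) configuration set by the C2-symmetric bisphosphine (the ligand antipode is used if the first pairing is mismatched), the closest known reaction type being the rhodium/DIOP-catalysed coupling of carboxylic acids with simple monosubstituted terminal allenes to branched allylic esters.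

Step 11
Reactants: 20 (1R)-3-methyl-1-[(1S,5R)-5-methyl-5-{(1S)-1-[(3-methylbutanoyl)oxy]prop-2-en-1-yl}-2-(propan-2-yl)cyclopent-2-en-1-yl]but-3-en-1-yl 4-(acetyloxy)benzoate
Product: 21 (3aS,4R,8S,8aR)-6,8a-dimethyl-8-[(3-methylbutanoyl)oxy]-3-(propan-2-yl)-1,3a,4,5,8,8a-hexahydroazulen-4-yl 4-(acetyloxy)benzoate
Conditions: second-generation Hoveyda–Grubbs catalyst (10 mol%), toluene (5 mM), 80 °C
Reagents that add atoms: none
Why: Ring-closing metathesis of the vinyl and methallyl groups, which are cis on the cyclopentene, closes the seven-membered ring with loss of ethene and leaves the trisubstituted cyclopentene untouched.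

Step 12
Reactants: 21 (3aS,4R,8S,8aR)-6,8a-dimethyl-8-[(3-methylbutanoyl)oxy]-3-(propan-2-yl)-1,3a,4,5,8,8a-hexahydroazulen-4-yl 4-(acetyloxy)benzoate
Product: 23 (3S,3aS,4R,8S,8aR)-3-hydroxy-6,8a-dimethyl-8-[(3-methylbutanoyl)oxy]-3-(propan-2-yl)-1,2,3,3a,4,5,8,8a-octahydroazulen-4-yl 4-(acetyloxy)benzoate, via tertiary hydroperoxide 22 (not isolated)
Conditions: Co(acac)2 (20 mol%), PhSiH3, O2 (1 atm), i-PrOH, 0 °C to rt; then PPh3
Reagents that add atoms: dioxygen, O=O
Why: Mukaiyama hydration, in which hydrogen-atom transfer to the unhindered CH terminus of the cyclopentene gives the tertiary radical that takes up O2 on the convex face (cis to H-3a, anti to the C4 aroyloxy group) to set (3S), while the C6=C7 alkene, shielded by the quaternary centre and deactivated by the allylic ester, reacts more slowly.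

Step 13
Reactants: 23 (3S,3aS,4R,8S,8aR)-3-hydroxy-6,8a-dimethyl-8-[(3-methylbutanoyl)oxy]-3-(propan-2-yl)-1,2,3,3a,4,5,8,8a-octahydroazulen-4-yl 4-(acetyloxy)benzoate
Product: 24 (3S,3aS,4R,8S,8aR)-3-hydroxy-6,8a-dimethyl-8-[(3-methylbutanoyl)oxy]-3-(propan-2-yl)-1,2,3,3a,4,5,8,8a-octahydroazulen-4-yl 4-hydroxybenzoate
Conditions: K2CO3 (10 mol%), MeOH, 0 °C
Reagents that add atoms: none
Why: Base-catalysed transesterification removes the activated phenolic acetate far faster than it touches the two hindered alkyl esters.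

**Compound list**

1 | 3-methylbut-3-en-1-ol | CC(=C)CCO | starting material
2 | 3-methylbut-3-enal | CC(=C)CC=O | intermediate
3 | 3-ethoxycyclopent-2-en-1-one | CCOC1=CC(=O)CC1 | starting material
4 | ethynyl(trimethyl)silane | C#C[Si](C)(C)C | starting material
5 | lithium 3-ethoxy-1-[(trimethylsilyl)ethynyl]cyclopent-2-en-1-olate (racemic) | CCOC1=CC(O[Li])(C#C[Si](C)(C)C)CC1 | intermediate
6 | 3-[(trimethylsilyl)ethynyl]cyclopent-2-en-1-one | C[Si](C)(C)C#CC1=CC(=O)CC1 | intermediate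
7 | bromomagnesium (3R)-3-methyl-3-[(trimethylsilyl)ethynyl]cyclopent-1-en-1-olate | C[Si](C)(C)C#C[C@]1(C)CCC(O[Mg]Br)=C1 | intermediate
8 | {[(3R)-3-methyl-3-[(trimethylsilyl)ethynyl]cyclopent-1-en-1-yl]oxy}tri(propan-2-yloxy)titanium | C[Si](C)(C)C#C[C@]1(C)CCC(O[Ti](OC(C)C)(OC(C)C)OC(C)C)=C1 | intermediate
9 | (2S,3R)-2-[(1R)-1-hydroxy-3-methylbut-3-en-1-yl]-3-methyl-3-[(trimethylsilyl)ethynyl]cyclopentan-1-one | C[Si](C)(C)C#C[C@]1(C)CCC(=O)[C@@H]1[C@H](O)CC(C)=C | intermediate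
10 | (2S,3R)-2-[(1R)-1-{[tert-butyl(dimethyl)silyl]oxy}-3-methylbut-3-en-1-yl]-3-methyl-3-[(trimethylsilyl)ethynyl]cyclopentan-1-one | C[Si](C)(C)C#C[C@]1(C)CCC(=O)[C@@H]1[C@H](O[Si](C)(C)C(C)(C)C)CC(C)=C | intermediate
11 | potassium (4R,5S)-5-[(1R)-1-{[tert-butyl(dimethyl)silyl]oxy}-3-methylbut-3-en-1-yl]-4-methyl-4-[(trimethylsilyl)ethynyl]cyclopent-1-en-1-olate | C[Si](C)(C)C#C[C@]1(C)CC=C(O[K])[C@@H]1[C@H](O[Si](C)(C)C(C)(C)C)CC(C)=C | intermediate
12 | (4R,5S)-5-[(1R)-1-{[tert-butyl(dimethyl)silyl]oxy}-3-methylbut-3-en-1-yl]-4-methyl-4-[(trimethylsilyl)ethynyl]cyclopent-1-en-1-yl trifluoromethanesulfonate | C[Si](C)(C)C#C[C@]1(C)CC=C(OS(=O)(=O)C(F)(F)F)[C@@H]1[C@H](O[Si](C)(C)C(C)(C)C)CC(C)=C | intermediate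
13 | tert-butyl(dimethyl){[(1R)-3-methyl-1-{(1S,5R)-5-methyl-2-(propan-2-yl)-5-[(trimethylsilyl)ethynyl]cyclopent-2-en-1-yl}but-3-en-1-yl]oxy}silane | C[Si](C)(C)C#C[C@]1(C)CC=C(C(C)C)[C@@H]1[C@H](O[Si](C)(C)C(C)(C)C)CC(C)=C | intermediate
14 | (1R)-1-[(1S,5R)-5-ethynyl-5-methyl-2-(propan-2-yl)cyclopent-2-en-1-yl]-3-methylbut-3-en-1-ol | C#C[C@]1(C)CC=C(C(C)C)[C@@H]1[C@H](O)CC(C)=C | intermediate
15 | (1R)-1-[(1S,5R)-5-[3-(dicyclohexylamino)prop-1-yn-1-yl]-5-methyl-2-(propan-2-yl)cyclopent-2-en-1-yl]-3-methylbut-3-en-1-ol | C1CCCCC1N(CC#C[C@]2(C)CC=C(C(C)C)[C@@H]2[C@H](O)CC(C)=C)C1CCCCC1 | intermediate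
16 | (1R)-3-methyl-1-[(1R,5S)-5-methyl-5-(propa-1,2-dien-1-yl)-2-(propan-2-yl)cyclopent-2-en-1-yl]but-3-en-1-ol | C=C=C[C@]1(C)CC=C(C(C)C)[C@@H]1[C@H](O)CC(C)=C | intermediate
17 | 4-(acetyloxy)benzoyl chloride | CC(=O)Oc1ccc(cc1)C(Cl)=O | starting material
18 | (1R)-3-methyl-1-[(1R,5S)-5-methyl-5-(propa-1,2-dien-1-yl)-2-(propan-2-yl)cyclopent-2-en-1-yl]but-3-en-1-yl 4-(acetyloxy)benzoate | C=C=C[C@]1(C)CC=C(C(C)C)[C@@H]1[C@H](OC(=O)c1ccc(OC(C)=O)cc1)CC(C)=C | intermediate
19 | 3-methylbutanoic acid | CC(C)CC(O)=O | starting material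
20 | (1R)-3-methyl-1-[(1S,5R)-5-methyl-5-{(1S)-1-[(3-methylbutanoyl)oxy]prop-2-en-1-yl}-2-(propan-2-yl)cyclopent-2-en-1-yl]but-3-en-1-yl 4-(acetyloxy)benzoate | C=C[C@H](OC(=O)CC(C)C)[C@]1(C)CC=C(C(C)C)[C@@H]1[C@H](OC(=O)c1ccc(OC(C)=O)cc1)CC(C)=C | intermediate
21 | (3aS,4R,8S,8aR)-6,8a-dimethyl-8-[(3-methylbutanoyl)oxy]-3-(propan-2-yl)-1,3a,4,5,8,8a-hexahydroazulen-4-yl 4-(acetyloxy)benzoate | CC1=C[C@H](OC(=O)CC(C)C)[C@]2(C)CC=C(C(C)C)[C@@H]2[C@H](OC(=O)c2ccc(OC(C)=O)cc2)C1 | intermediate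
22 | (3S,3aS,4R,8S,8aR)-3-hydroperoxy-6,8a-dimethyl-8-[(3-methylbutanoyl)oxy]-3-(propan-2-yl)-1,2,3,3a,4,5,8,8a-octahydroazulen-4-yl 4-(acetyloxy)benzoate | CC1=C[C@H](OC(=O)CC(C)C)[C@]2(C)CC[C@](OO)(C(C)C)[C@@H]2[C@H](OC(=O)c2ccc(OC(C)=O)cc2)C1 | intermediate
23 | (3S,3aS,4R,8S,8aR)-3-hydroxy-6,8a-dimethyl-8-[(3-methylbutanoyl)oxy]-3-(propan-2-yl)-1,2,3,3a,4,5,8,8a-octahydroazulen-4-yl 4-(acetyloxy)benzoate | CC1=C[C@H](OC(=O)CC(C)C)[C@]2(C)CC[C@](O)(C(C)C)[C@@H]2[C@H](OC(=O)c2ccc(OC(C)=O)cc2)C1 | intermediate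
24 | (3S,3aS,4R,8S,8aR)-3-hydroxy-6,8a-dimethyl-8-[(3-methylbutanoyl)oxy]-3-(propan-2-yl)-1,2,3,3a,4,5,8,8a-octahydroazulen-4-yl 4-hydroxybenzoate | CC1=C[C@H](OC(=O)CC(C)C)[C@]2(C)CC[C@](O)(C(C)C)[C@@H]2[C@H](OC(=O)c2ccc(O)cc2)C1 | target

**Step count:** 13 steps in total; longest linear sequence 12 steps (3 → 24, steps 2–13).

**Steps most likely to fail**

Step 3. The 1,4-selective asymmetric methylation is established for six-membered enynones but not for this five-membered one, and the syn sense of the one-pot titanium aldol may be weak. The fallback sets out from 6 and comes back at 9. The same copper-catalysed 1,4-methylation is run, but the bromomagnesium enolate 7 is quenched with Me3SiCl and isolated as trimethyl{[(3R)-3-methyl-3-[(trimethylsilyl)ethynyl]cyclopent-1-en-1-yl]oxy}silane F1. A fluoride-promoted aldol of F1 with 2 (catalytic tris(dimethylamino)sulfonium difluorotrimethylsilicate, THF, −78 °C) goes through an open transition state and is syn-selective whatever the enolate geometry. It gives (2S,3R)-3-methyl-2-{(1R)-3-methyl-1-[(trimethylsilyl)oxy]but-3-en-1-yl}-3-[(trimethylsilyl)ethynyl]cyclopentan-1-one F2, and citric acid in MeOH then frees the alcohol 9.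

Step 10 (the proposed new method). Branched C–O bond formation next to a quaternary carbon may be slow, may turn linear, or may give the wrong C8 epimer. The fallback uses known chemistry, sets out from 14 and comes back at 20.
- Alkynol 14 is acylated with 17 (pyridine, DMAP) to (1R)-1-[(1S,5R)-5-ethynyl-5-methyl-2-(propan-2-yl)cyclopent-2-en-1-yl]-3-methylbut-3-en-1-yl 4-(acetyloxy)benzoate F3.
- Markovnikov hydration of the alkyne (Ph3PAuNTf2, aqueous dioxane) gives the methyl ketone (1R)-1-[(1S,5R)-5-acetyl-5-methyl-2-(propan-2-yl)cyclopent-2-en-1-yl]-3-methylbut-3-en-1-yl 4-(acetyloxy)benzoate F4.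
- α-Methylenation (paraformaldehyde, N-methylanilinium trifluoroacetate, THF, reflux) gives the vinyl ketone (1R)-3-methyl-1-[(1S,5R)-5-methyl-5-(prop-2-enoyl)-2-(propan-2-yl)cyclopent-2-en-1-yl]but-3-en-1-yl 4-(acetyloxy)benzoate F5.
- Corey–Bakshi–Shibata reduction (Me-CBS oxazaborolidine enantiomer chosen for the (S) carbinol, catecholborane, toluene, −78 °C) gives (1R)-1-[(1S,5R)-5-[(1S)-1-hydroxyprop-2-en-1-yl]-5-methyl-2-(propan-2-yl)cyclopent-2-en-1-yl]-3-methylbut-3-en-1-yl 4-(acetyloxy)benzoate F6.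
- Acylation of F6 with 3-methylbutanoic anhydride and DMAP gives 20.

Step 12. The two trisubstituted alkenes may not be told apart well enough by the cobalt hydride. The fallback sets out from 21 and comes back at 23. Epoxidation with mCPBA (1.0 equiv, NaHCO3, CH2Cl2, −20 °C) takes the more electron-rich cyclopentene from the convex face and gives the 2,3-epoxide of 21 with the oxirane oxygen cis to H-3a F7. Ring opening at the secondary carbon with PhSeSePh/NaBH4 in EtOH gives the 2-(phenylselanyl) derivative of 23 with the selanyl group trans to the 3-hydroxy group F8. Bu3SnH with AIBN in toluene at 80 °C then removes selenium to give 23.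

**Further compounds**

F1 | step 3 | trimethyl{[(3R)-3-methyl-3-[(trimethylsilyl)ethynyl]cyclopent-1-en-1-yl]oxy}silane | C[Si](C)(C)C#C[C@]1(C)CCC(O[Si](C)(C)C)=C1
F2 | step 3 | (2S,3R)-3-methyl-2-{(1R)-3-methyl-1-[(trimethylsilyl)oxy]but-3-en-1-yl}-3-[(trimethylsilyl)ethynyl]cyclopentan-1-one | C[Si](C)(C)C#C[C@]1(C)CCC(=O)[C@@H]1[C@H](O[Si](C)(C)C)CC(C)=C
F3 | step 10 | (1R)-1-[(1S,5R)-5-ethynyl-5-methyl-2-(propan-2-yl)cyclopent-2-en-1-yl]-3-methylbut-3-en-1-yl 4-(acetyloxy)benzoate | C#C[C@]1(C)CC=C(C(C)C)[C@@H]1[C@H](OC(=O)c1ccc(OC(C)=O)cc1)CC(C)=C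
F4 | step 10 | (1R)-1-[(1S,5R)-5-acetyl-5-methyl-2-(propan-2-yl)cyclopent-2-en-1-yl]-3-methylbut-3-en-1-yl 4-(acetyloxy)benzoate | CC(=O)[C@]1(C)CC=C(C(C)C)[C@@H]1[C@H](OC(=O)c1ccc(OC(C)=O)cc1)CC(C)=C
F5 | step 10 | (1R)-3-methyl-1-[(1S,5R)-5-methyl-5-(prop-2-enoyl)-2-(propan-2-yl)cyclopent-2-en-1-yl]but-3-en-1-yl 4-(acetyloxy)benzoate | C=CC(=O)[C@]1(C)CC=C(C(C)C)[C@@H]1[C@H](OC(=O)c1ccc(OC(C)=O)cc1)CC(C)=C
F6 | step 10 | (1R)-1-[(1S,5R)-5-[(1S)-1-hydroxyprop-2-en-1-yl]-5-methyl-2-(propan-2-yl)cyclopent-2-en-1-yl]-3-methylbut-3-en-1-yl 4-(acetyloxy)benzoate | C=C[C@H](O)[C@]1(C)CC=C(C(C)C)[C@@H]1[C@H](OC(=O)c1ccc(OC(C)=O)cc1)CC(C)=C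
F7 | step 12 | 2,3-epoxide of 21 with the oxirane oxygen cis to H-3a | CC1=C[C@H](OC(=O)CC(C)C)[C@]2(C)C[C@H]3O[C@@]3(C(C)C)[C@@H]2[C@H](OC(=O)c2ccc(OC(C)=O)cc2)C1
F8 | step 12 | 2-(phenylselanyl) derivative of 23 with the selanyl group trans to the 3-hydroxy group | CC1=C[C@H](OC(=O)CC(C)C)[C@]2(C)C[C@H]([Se]c3ccccc3)[C@](O)(C(C)C)[C@@H]2[C@H](OC(=O)c2ccc(OC(C)=O)cc2)C1
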